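The retrosynthesis first removes the epoxide oxygen and the lactone C–O bonds, which leaves an allyl group and a benzyl ester on C12. It then cuts C6–C7 and C5–O (ring B), then C9–C10, and last a temporary C6–C7 aldol bond between a ring A enone and a ring C enal.
The key step rests on this feature: in ring B only CH2-6 lies between C5 (tertiary OH) and C7 (equatorial β oxygen), and the C5 hydroxyl is 1,3-diaxial on the α face to the C1 acetate of ring A. A C7 aldehyde, a C5=C6 methylene and the 1α-acetate can therefore form C6–C7 and C5–O in one cationic event.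
In the forward direction ring C comes from ring contraction of a desymmetrised cyclohexene and ring A from 4,4-dimethylcyclohexane-1,3-dione. A vinylogous aldol joins them at C6–C7, an anionic oxy-Cope shift moves the link to C9–C10 and frees the aldehyde and the methylene, the Prins step re-forms C6–C7 and closes ring B, and the spiro lactone and its epoxide come last.
Stereochemistry: C14 and C12 come from alkaloid-mediated anhydride opening and anti alkylation, and a CBS-made 1β-carbinol relays through the chair oxy-Cope to C10 and C9. C8 and C14 are set by equilibration, C1 is re-set to α by a second CBS reduction, C7 and C5 arise in the Prins step, and C15/C16 come from bromohydrin formation on the open face followed by closure with inversion.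

Key step: step 20

Remark on numbering: ring A = C1–C5, C10; ring B = C5–C10; ring C = C8, C9, C11, C12 (spiro), C14; lactone = C12, C13 (C=O), O, C16, C15; α is the face opposite to the C10 methyl.
Remark on step 1: quinidine is assumed to be the cinchona alkaloid that gives hemiester 2 as drawn; if the sense is the reverse, quinine takes its place.

Step 1
Reactants: 1 cis-cyclohex-4-ene-1,2-dicarboxylic anhydride
Product: 2 (1R,6S)-6-(benzyloxycarbonyl)cyclohex-3-ene-1-carboxylic acid
Conditions: BnOH (3 equiv), quinidine (1.1 equiv), toluene, −55 °C; 2 M HCl wash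
Reagents that add atoms: benzyl alcohol, OCc1ccccc1
Why: Alkaloid-mediated desymmetrising alcoholysis of a meso anhydride, well tried on this very substrate, tells the two enantiotopic carbonyl groups apart and thereby fixes the future C14 (acid-bearing) and C12 (ester-bearing) carbons in the absolute sense.

Step 2
Reactants: 2 hemiester; 3 allyl bromide
Product: 5 1-allyl 2-benzyl (1R,2S)-2-allylcyclohex-4-ene-1,2-dicarboxylate, via lithium carboxylate 4 (not isolated)
Conditions: LDA (2.2 equiv), THF, −78 to −20 °C; 3 (1.1 equiv), −78 to 0 °C; then DMF, 3 (2 equiv), 40 °C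
Reagents that add atoms: allyl bromide, C=CCBr
Why: Dianion alkylation of a half-ester: only the carbon α to the ester (C12) is enolised beside the carboxylate, allyl bromide enters anti to the neighbouring carboxylate so that the quaternary centre C12 is set with allyl trans to the C14 carboxyl, and the carboxylate is then O-allylated in the same flask.

Step 3
Reactants: 5 allyl benzyl diester
Product: 6 4,5-epoxide of 5 (oxirane trans to the ester groups)
Conditions: mCPBA (1.05 equiv), CH2Cl2, 0 °C
Reagents that add atoms: 3-chloroperoxybenzoic acid, O=C(OO)c1cccc(Cl)c1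
Why: Prilezhaev epoxidation picks the cis-disubstituted ring alkene, which is far more nucleophilic than the two monosubstituted allyl groups, and the oxirane configuration (drawn for attack anti to the esters) is erased in the next step.

Step 4
Reactants: 6 epoxide
Product: 7 4-allyl 1-benzyl 2-allyl-2,3-bis(2-oxoethyl)butanedioate (C12 and C14 as in 5)
Conditions: H5IO6 (1.3 equiv), THF–H2O, 0 °C to rt
Reagents that add atoms: water, O
Why: Periodic acid hydrolyses the epoxide and cleaves the resulting glycol (Malaprade cleavage) in one operation to the 1,6-dialdehyde without touching the terminal alkenes or the two stereocentres.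

Step 5
Reactants: 7 dialdehyde
Product: 8 ring C enal, 1-allyl 2-benzyl 2-allyl-5-formylcyclopent-4-ene-1,2-dicarboxylate (ester groups cis)
Conditions: Bn2NH·CF3CO2H (0.3 equiv), toluene, 50 °C
Reagents that add atoms: none
Why: Amine-salt-catalysed intramolecular aldol condensation of a 1,6-dialdehyde gives the cyclopentenecarbaldehyde, and the enamine forms and reacts at C8 (next to tertiary C14) rather than at neopentyl C11 (next to quaternary C12), so that C8 adds to the C9 aldehyde and the C8=C9 enal results.

Step 6
Reactants: 9 4,4-dimethylcyclohexane-1,3-dione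
Product: 10 2,4,4-trimethylcyclohexane-1,3-dione
Conditions: MeI, KOH, MeOH–H2O, 60 °C
Reagents that add atoms: iodomethane, CI
Why: C-Alkylation of the enolate of a cyclic 1,3-diketone at the doubly activated carbon brings in the future C10 methyl group.

Step 7
Reactants: 10 trimethyl diketone
Product: 11 3-isobutoxy-2,6,6-trimethylcyclohex-2-en-1-one
Conditions: i-BuOH, TsOH·H2O (cat.), toluene, reflux, Dean–Stark trap
Reagents that add atoms: 2-methylpropan-1-ol, CC(C)CO
Why: Acid-catalysed vinylogous ester formation takes place at the carbonyl remote from the gem-dimethyl group, which leaves the hindered carbonyl (future C5) as the ketone.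

Step 8
Reactants: 11 vinylogous ester
Product: 13 2,3,4,4-tetramethylcyclohex-2-en-1-one, via tertiary carbinol 12 (not isolated)
Conditions: MeLi, Et2O, −78 °C to rt; then 1 M HCl, THF, rt
Reagents that add atoms: methyllithium, [Li]C
Why: Stork–Danheiser sequence: 1,2-addition of methyllithium to the vinylogous ester brings in C6 and acid hydrolysis of carbinol 12 with allylic transposition gives the tetrasubstituted enone that has its carbonyl at C1.

Step 9
Reactants: 13 ring A enone
Product: 14 tert-butyldimethylsilyl dienol ether, 1-silyloxy-2,4,4-trimethyl-3-methylenecyclohex-1-ene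
Conditions: TBSOTf, Et3N, CH2Cl2, 0 °C to rt
Reagents that add atoms: tert-butyldimethylsilyl triflate, CC(C)(C)[Si](C)(C)OS(=O)(=O)C(F)(F)F
Why: Soft enolisation under equilibrating conditions gives the linearly conjugated dienol silyl ether, and since C4 is quaternary the C6 methyl group holds the only γ-hydrogens.

Step 10
Reactants: 8 ring C enal; 14 ring A dienol silyl ether
Product: 15 enone aldol (C7 carbinol between C6H2 of the ring A enone and C8 of the ring C cyclopentene, both C7 epimers)
Conditions: BF3·OEt2 (1.1 equiv), CH2Cl2, −78 °C; aq. NaHCO3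
Reagents that add atoms: none
Why: Vinylogous Mukaiyama aldol addition: the dienol ether reacts at its unhindered γ-terminus C6 and the Lewis-acid-bound enal at its carbonyl carbon, which forms C6–C7, and both C7 epimers are carried on because C7 becomes trigonal in step 13.

Step 11
Reactants: 15 enone aldol
Product: 16 (1R)-allylic alcohol (1β-OH) of 15
Conditions: (S)-2-methyl-CBS-oxazaborolidine (0.5 equiv), catecholborane (3 equiv), toluene, −78 to −40 °C; pH 7 buffer
Reagents that add atoms: none
Why: Corey–Bakshi–Shibata reduction under catalyst control: the fully substituted alkene flank acts as the large group, so the (S)-catalyst should give the (1R) carbinol (1β-OH), and catecholborane at low temperature leaves esters and isolated alkenes alone.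

Step 12
Reactants: 16 diol allyl ester
Product: 17 potassium C14 carboxylate of the diol
Conditions: Pd(PPh3)4 (3 mol %), potassium 2-ethylhexanoate (1.0 equiv), EtOAc–CH2Cl2, rt
Reagents that add atoms: potassium 2-ethylhexanoate, CCCCC(CC)C(=O)[O-].[K+]
Why: Tsuji–Trost-type cleavage of the allyl ester by zerovalent palladium, the 2-ethylhexanoate acting as allyl acceptor, delivers the potassium carboxylate under neutral conditions, while the C-allyl group and the free allylic alcohols are not ionised.

Step 13
Reactants: 17 potassium carboxylate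
Product: 20 seco ring B hydroxy aldehyde acid (C9–C10 bond, C5 methylene, C7 aldehyde, 1β-OH, C14 carboxyl α; C8 epimers), via tripotassium dialkoxide 18 (not isolated), via tripotassium enolate 19 (not isolated)
Conditions: KH (3 equiv), 18-crown-6 (3 equiv), THF, 0 to 55 °C; AcOH, −78 °C
Reagents that add atoms: none
Why: Anionic oxy-Cope rearrangement: the C7 alkoxide drives the [3,3] shift of the C9=C8–C7–C6–C5=C10 diene through a chair (a boat would press C4 against C14), which places H9 anti to the C10 methyl, the pseudoaxial 1β-oxide shields the β face of ring A so that C9 bonds to the α face of C10, the α-oriented carboxyl groups on C12 and C14 favour the matching β face of ring C, and the C14 carboxylate can neither be attacked by the C7 alkoxide nor acidify H14.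

Step 14
Reactants: 20 hydroxy aldehyde acid
Product: 21 methyl ester of 20
Conditions: MeI, K2CO3, DMF, rt
Reagents that add atoms: iodomethane, CI
Why: O-Alkylation of the potassium carboxylate with iodomethane gives the normal (open) methyl ester without affecting the hindered secondary alcohol.

Step 15
Reactants: 21 aldehyde methyl ester
Product: 23 all-trans dimethyl acetal (C8 α-CH(OMe)2, C14 β-CO2Me, 1β-OH), via all-trans aldehyde 22 (not isolated)
Conditions: NaOMe (0.3 equiv), MeOH, rt; then CSA (0.5 equiv), HC(OMe)3, rt
Reagents that add atoms: trimethyl orthoformate, COC(OC)OC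
Why: Methoxide equilibrates the two enolisable centres C8 and C14 to the all-trans cyclopentane, in which the formyl group is trans to the bulky C9 substituent and the C14 ester trans to the formyl group and to the C12 ester, the hindered quaternary benzyl ester resisting exchange, and acid-catalysed acetalisation then masks the aldehyde.

Step 16
Reactants: 23 1β-alcohol acetal
Product: 24 C1 ketone acetal
Conditions: Dess–Martin periodinane, CH2Cl2, rt
Reagents that add atoms: none
Why: Dess–Martin oxidation removes the 1β-carbinol centre, whose relay task is done, under neutral conditions that spare acetal, esters and alkenes.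

Step 17
Reactants: 24 C1 ketone acetal
Product: 25 (1S)-alcohol acetal (1α-OH)
Conditions: (R)-2-methyl-CBS-oxazaborolidine (1 equiv), catecholborane (2 equiv), toluene, −40 to −10 °C; pH 7 buffer
Reagents that add atoms: none
Why: Corey–Bakshi–Shibata reduction under catalyst control: the oxazaborolidine binds the carbonyl lone pair on the CH2-2 side, treats quaternary C10 as the large flank and delivers hydride to the β face to give the (1S) 1α-alcohol, the same sense as Felkin–Anh attack anti to the bulky cyclopentyl substituent on C10, while acetal, esters and alkenes are inert to catecholborane.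

Step 18
Reactants: 25 1α-alcohol acetal
Product: 26 1α-acetate acetal
Conditions: Ac2O, DMAP, Et3N, CH2Cl2, 40 °C
Reagents that add atoms: acetic anhydride, CC(=O)OC(C)=O
Why: DMAP-catalysed acylation with gentle heating overcomes the hindrance of the axial neopentyl-type 1α-alcohol and installs the acetate that the key step needs.

Step 19
Reactants: 26 1α-acetate acetal
Product: 27 seco ring B aldehyde (C7 aldehyde on C8, C5 methylene, 1α-acetate, C12 allyl and benzyl ester, C14 methyl ester)
Conditions: PPTS (0.2 equiv), acetone–H2O (10:1), 45 °C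
Reagents that add atoms: water, O
Why: Mild acid-catalysed acetal hydrolysis frees the C7 aldehyde, whose α-centre C8 already has its thermodynamic configuration, under conditions too weak to trigger cyclisation onto the methylene group.

Step 20
Reactants: 27 seco ring B aldehyde
Product: 29 tricyclic 5α,7β-diol 1α-acetate, via dioxanylium ion 28 (not isolated)
Conditions: Me2AlCl (3 equiv), CH2Cl2, −78 to −30 °C; then aq. NaHCO3, 0 °C
Reagents that add atoms: water, O
Why: Me2AlCl binds the C7 aldehyde, the terminal carbon C6 of the 1,1-disubstituted alkene attacks it and the charge lands on tertiary C5 (Prins reaction; a concerted ene path is closed because C4 and C10 carry no hydrogen). Ring B closes 6-endo-trig at the alkene (exo at the carbonyl) through a chair in which C11 on C9, C14 on C8 and the aluminium-bound oxygen are all equatorial, so the fixed trans C8/C9 pair makes the C7 oxygen β. The carbonyl oxygen of the axial 1α-acetate sits 1,3-diaxial to the α lobe of the empty orbital and closes the six-membered 1,3-dioxan-2-ylium ion 28, so oxygen reaches C5 only from the α face and the decalin is trans. Water adds to the acetoxonium carbon and the orthoacid collapses to the tertiary C5 alcohol and the secondary C1 acetate, any 5-acetate formed first relaxing by 1,3-acyl shift to the less crowded O1. The closest known reaction type is the Lewis acid Prins cyclisation of an aldehyde with a 1,1-disubstituted alkene that ends by capture with a neighbouring ester carbonyl. The step needs this capture to outrun loss of H6, chloride or methyl transfer from aluminium and methyl shifts from C4 or C10, which the pre-organised 1,3-diaxial acetate and the low temperature should secure.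

Step 21
Reactants: 29 tricyclic diol acetate
Product: 30 C12 (2-oxoethyl) benzyl ester
Conditions: O3, CH2Cl2, −78 °C; Me2S, −78 °C to rt
Reagents that add atoms: ozone, [O-][O+]=O
Why: Ozonolysis with reductive work-up cleaves the only remaining C=C bond, the allyl group, to the C15–C16 acetaldehyde arm.

Step 22
Reactants: 30 aldehyde benzyl ester
Product: 32 spiro lactol (16-hydroxy γ-lactone, C16 epimers), via aldehyde acid 31 (not isolated)
Conditions: H2 (1 atm), Pd/C (10 %), EtOAc, rt
Reagents that add atoms: none
Why: Hydrogenolysis of the benzyl ester meets no C=C bond at this stage, and the freed C13 acid adds to the C16 aldehyde to give the five-membered pseudo-acid lactol, whose C16 configuration is of no consequence.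

Step 23
Reactants: 32 spiro lactol
Product: 34 spiro enol lactone 1,7-diacetate (C15=C16), via acetoxy lactone 33 (not isolated)
Conditions: Ac2O, NaOAc, 90 °C
Reagents that add atoms: acetic anhydride, CC(=O)OC(C)=O
Why: Acetylation and enol lactonisation of a γ-aldehydo acid by the acetic anhydride–acetate method: the 7β-hydroxyl is acetylated, lactol acetate 33 loses acetic acid toward C15, which holds the only β-hydrogens, quaternary C12 keeps the double bond from moving into conjugation, and the hindered tertiary 5-hydroxyl stays free.

Step 24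
Reactants: 34 spiro enol lactone
Product: 35 15-bromo-16-hydroxy lactone (bromine on the C11 side of the lactone ring)
Conditions: NBS (1.05 equiv), THF–H2O (5:1), 0 °C
Reagents that add atoms: N-bromosuccinimide, O=C1CCC(=O)N1Br; water, O
Why: Bromohydrin formation on an enol ester: electrophilic bromine adds to the nucleophilic carbon C15 from the face of the lactone ring that looks toward C11H2, the other face being covered by the cis (β) C14 ester, water caps the acyloxy-stabilised cation at C16, and this sets C15 for the inversion to come.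

Step 25
Reactants: 35 bromo lactol
Product: 36 spirocaesalmin
Conditions: AgOTf (1.2 equiv), 2,6-di-tert-butyl-4-methylpyridine (1.5 equiv), 4 Å molecular sieves, CH2Cl2, −40 to 0 °C, dark
Reagents that add atoms: none
Why: Proposed new method: silver-assisted departure of bromide with backside attack by the trans lactol oxygen (the C16 epimers interconvert through the open aldehyde acid) should close the oxirane with inversion at C15, that is on the C14 side which direct oxygen transfer to 34 is not expected to reach, under non-basic conditions that avoid enolisation at C15; the closest known reaction type is the closure of glycal-derived trans-halohydrins (2-halo lactols) to 1,2-anhydro sugars and, more generally, halohydrin-to-epoxide cyclisation.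

Compound list
1 | cis-cyclohex-4-ene-1,2-dicarboxylic anhydride (meso) | O=C1OC(=O)[C@H]2CC=CC[C@@H]12 | starting material
2 | (1R,6S)-6-(benzyloxycarbonyl)cyclohex-3-ene-1-carboxylic acid | O=C(OCc1ccccc1)[C@H]1CC=CC[C@H]1C(=O)O | intermediate
3 | allyl bromide | C=CCBr | starting material
4 | lithium (1R,6S)-6-allyl-6-(benzyloxycarbonyl)cyclohex-3-ene-1-carboxylate | C=CC[C@]1(C(=O)OCc2ccccc2)CC=CC[C@H]1C(=O)[O-].[Li+] | intermediate
5 | 1-allyl 2-benzyl (1R,2S)-2-allylcyclohex-4-ene-1,2-dicarboxylate | C=CC[C@]1(C(=O)OCc2ccccc2)CC=CC[C@H]1C(=O)OCC=C | intermediate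
6 | 4,5-epoxide of 5, oxirane trans to the ester groups | C=CC[C@]1(C(=O)OCc2ccccc2)C[C@@H]2O[C@@H]2C[C@H]1C(=O)OCC=C | intermediate
7 | 4-allyl 1-benzyl 2-allyl-2,3-bis(2-oxoethyl)butanedioate | C=CC[C@@](CC=O)(C(=O)OCc1ccccc1)[C@@H](CC=O)C(=O)OCC=C | intermediate
8 | ring C enal, 1-allyl 2-benzyl 2-allyl-5-formylcyclopent-4-ene-1,2-dicarboxylate, esters cis | O=CC1=CC[C@](CC=C)(C(=O)OCc2ccccc2)[C@@H]1C(=O)OCC=C | intermediate
9 | 4,4-dimethylcyclohexane-1,3-dione | CC1(C)CCC(=O)CC1=O | starting material
10 | 2,4,4-trimethylcyclohexane-1,3-dione | CC1C(=O)CCC(C)(C)C1=O | intermediate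
11 | 3-isobutoxy-2,6,6-trimethylcyclohex-2-en-1-one | CC1=C(OCC(C)C)CCC(C)(C)C1=O | intermediate
12 | 3-isobutoxy-1,2,6,6-tetramethylcyclohex-2-en-1-ol (racemic) | CC1=C(OCC(C)C)CCC(C)(C)C1(C)O | intermediate
13 | 2,3,4,4-tetramethylcyclohex-2-en-1-one | CC1=C(C)C(C)(C)CCC1=O | intermediate
14 | tert-butyl(dimethyl)[(2,4,4-trimethyl-3-methylenecyclohex-1-en-1-yl)oxy]silane | CC1=C(O[Si](C)(C)C(C)(C)C)CCC(C)(C)C1=C | intermediate
15 | enone aldol, C7 epimers | CC1=C(CC(O)C2=CC[C@](CC=C)(C(=O)OCc3ccccc3)[C@@H]2C(=O)OCC=C)C(C)(C)CCC1=O | intermediate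
16 | (1R)-allylic alcohol (1β-OH), C7 epimers | CC1=C(CC(O)C2=CC[C@](CC=C)(C(=O)OCc3ccccc3)[C@@H]2C(=O)OCC=C)C(C)(C)CC[C@H]1O | intermediate
17 | potassium C14 carboxylate of the diol | CC1=C(CC(O)C2=CC[C@](CC=C)(C(=O)OCc3ccccc3)[C@@H]2C(=O)[O-])C(C)(C)CC[C@H]1O.[K+] | intermediate
18 | tripotassium salt, C1 and C7 alkoxides and C14 carboxylate | CC1=C(CC([O-])C2=CC[C@](CC=C)(C(=O)OCc3ccccc3)[C@@H]2C(=O)[O-])C(C)(C)CC[C@H]1[O-].[K+].[K+].[K+] | intermediate
19 | tripotassium salt after the shift, C7=C8 enolate, C1 alkoxide, C14 carboxylate | [O-]C=C1[C@H](C[C@](CC=C)(C(=O)OCc2ccccc2)[C@@H]1C(=O)[O-])[C@]3(C)C(=C)C(C)(C)CC[C@H]3[O-].[K+].[K+].[K+] | intermediate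
20 | seco ring B hydroxy aldehyde acid, 1β-OH, C14 carboxyl α, C8 epimers | O=CC1[C@H](C[C@](CC=C)(C(=O)OCc2ccccc2)[C@@H]1C(=O)O)[C@]3(C)C(=C)C(C)(C)CC[C@H]3O | intermediate
21 | methyl ester of 20 | O=CC1[C@H](C[C@](CC=C)(C(=O)OCc2ccccc2)[C@@H]1C(=O)OC)[C@]3(C)C(=C)C(C)(C)CC[C@H]3O | intermediate
22 | all-trans aldehyde, 1β-OH | O=C[C@@H]1[C@H](C[C@](CC=C)(C(=O)OCc2ccccc2)[C@H]1C(=O)OC)[C@]3(C)C(=C)C(C)(C)CC[C@H]3O | intermediate
23 | all-trans dimethyl acetal, 1β-OH | COC(OC)[C@@H]1[C@H](C[C@](CC=C)(C(=O)OCc2ccccc2)[C@H]1C(=O)OC)[C@]3(C)C(=C)C(C)(C)CC[C@H]3O | intermediate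
24 | C1 ketone acetal | COC(OC)[C@@H]1[C@H](C[C@](CC=C)(C(=O)OCc2ccccc2)[C@H]1C(=O)OC)[C@]3(C)C(=C)C(C)(C)CCC3=O | intermediate
25 | 1α-alcohol acetal | COC(OC)[C@@H]1[C@H](C[C@](CC=C)(C(=O)OCc2ccccc2)[C@H]1C(=O)OC)[C@]3(C)C(=C)C(C)(C)CC[C@@H]3O | intermediate
26 | 1α-acetate acetal | COC(OC)[C@@H]1[C@H](C[C@](CC=C)(C(=O)OCc2ccccc2)[C@H]1C(=O)OC)[C@]3(C)C(=C)C(C)(C)CC[C@@H]3OC(C)=O | intermediate
27 | seco ring B aldehyde (precursor of the key step) | O=C[C@@H]1[C@H](C[C@](CC=C)(C(=O)OCc2ccccc2)[C@H]1C(=O)OC)[C@]3(C)C(=C)C(C)(C)CC[C@@H]3OC(C)=O | intermediate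
28 | O1,O5-bridged 2-methyl-1,3-dioxan-2-ylium ion, C7 chlorodimethylaluminate | COC(=O)[C@H]1[C@@H]2[C@@H](O[Al-](C)(C)Cl)C[C@@]3(OC(C)=[O+]4)C(C)(C)CC[C@H]4[C@]3(C)[C@H]2C[C@]1(CC=C)C(=O)OCc1ccccc1 | intermediate
29 | tricyclic 5α,7β-diol 1α-acetate (product of the key step) | COC(=O)[C@H]1[C@@H]2[C@@H](O)C[C@@]3(O)C(C)(C)CC[C@H](OC(C)=O)[C@]3(C)[C@H]2C[C@]1(CC=C)C(=O)OCc1ccccc1 | intermediate
30 | C12 (2-oxoethyl) benzyl ester | COC(=O)[C@H]1[C@@H]2[C@@H](O)C[C@@]3(O)C(C)(C)CC[C@H](OC(C)=O)[C@]3(C)[C@H]2C[C@]1(CC=O)C(=O)OCc1ccccc1 | intermediate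
31 | C12 (2-oxoethyl) carboxylic acid | COC(=O)[C@H]1[C@@H]2[C@@H](O)C[C@@]3(O)C(C)(C)CC[C@H](OC(C)=O)[C@]3(C)[C@H]2C[C@]1(CC=O)C(=O)O | intermediate
32 | spiro lactol, C16 epimers | COC(=O)[C@H]1[C@@H]2[C@@H](O)C[C@@]3(O)C(C)(C)CC[C@H](OC(C)=O)[C@]3(C)[C@H]2C[C@@]14CC(O)OC4=O | intermediate
33 | 1,7,16-triacetate (16-acetoxy lactone), C16 epimers | COC(=O)[C@H]1[C@@H]2[C@@H](OC(C)=O)C[C@@]3(O)C(C)(C)CC[C@H](OC(C)=O)[C@]3(C)[C@H]2C[C@@]14CC(OC(C)=O)OC4=O | intermediate
34 | spiro enol lactone 1,7-diacetate | COC(=O)[C@H]1[C@@H]2[C@@H](OC(C)=O)C[C@@]3(O)C(C)(C)CC[C@H](OC(C)=O)[C@]3(C)[C@H]2C[C@@]14C=COC4=O | intermediate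
35 | 15-bromo-16-hydroxy lactone, Br on the C11 side, OH drawn trans to Br | COC(=O)[C@H]1[C@@H]2[C@@H](OC(C)=O)C[C@@]3(O)C(C)(C)CC[C@H](OC(C)=O)[C@]3(C)[C@H]2C[C@@]14[C@H](Br)[C@@H](O)OC4=O | intermediate
36 | spirocaesalmin | COC(=O)[C@H]1[C@@H]2[C@@H](OC(C)=O)C[C@@]3(O)C(C)(C)CC[C@H](OC(C)=O)[C@]3(C)[C@H]2C[C@]12C(=O)O[C@@H]1O[C@@H]12 | target

Total step count: 25. Longest linear sequence: 21 steps (steps 1–5 and 10–25).

Steps most likely to fail

Step 25 (labelled).
What may go wrong: the bromo lactol may open to the aldehyde acid. This can be followed by enolisation at C15, which loses its configuration, or by attack of the carboxyl oxygen on C15, and either process may outrun oxirane closure.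
Fallback: it sets out from enol lactone 34 and comes back at 36.
- Oxygen is transferred directly with dimethyldioxirane in acetone–CH2Cl2 at −20 °C, a known epoxidation of enol esters and enol lactones.
- The open face of 34 is the C11 side, so poor facial selectivity must be expected and the two epoxides would have to be separated.
- A fructose-derived chiral dioxirane (Shi epoxidation) can be used to lean on reagent control.
- The fallback makes no new compound (F0).

Step 13.
What may go wrong: the C6–C7 bond may break heterolytically (retro-allylation of the alkoxide), or the substrate may simply stay inert because of the steric compression at the forming quaternary centre.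
Fallback: it sets out from enal 8 and enone 13 and comes back at ketone 24.
- The thermodynamic potassium dienolate of 13 (KOt-Bu, t-BuOH–THF, 0 °C) is added through its α-carbon C10 to C9 of 8. This deconjugative Michael addition is the polar counterpart of the sigmatropic shift and gives the keto aldehyde allyl ester F1.
- Pd(PPh3)4 and morpholine give the keto aldehyde acid F2.
- MeI and K2CO3 give the keto aldehyde methyl ester F3.
- NaOMe followed by CSA and HC(OMe)3, as in step 15, leads to 24.
- Steps 11 and 16 drop out, but the C10 face is then steered only by ring C, so diastereomers would have to be separated.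

Step 17.
What may go wrong: hydride delivery to the carbonyl flanked by quaternary C10 may show poor facial selectivity, or the reduction may be too slow.
Fallback: it sets out from the 1β-alcohol 23 and comes back at the 1α-alcohol 25, bypassing steps 16 and 17.
- Mitsunobu inversion (4-nitrobenzoic acid, PPh3, DIAD, toluene, rt to 60 °C) gives the 1α-(4-nitrobenzoate) acetal F4.
- K2CO3 in MeOH then cleaves F4 to 25.

Further compounds
F0 | step 25 | none | none
F1 | step 13 | keto aldehyde allyl ester | O=CC1[C@H](C[C@](CC=C)(C(=O)OCc2ccccc2)[C@@H]1C(=O)OCC=C)[C@]3(C)C(=C)C(C)(C)CCC3=O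
F2 | step 13 | keto aldehyde acid | O=CC1[C@H](C[C@](CC=C)(C(=O)OCc2ccccc2)[C@@H]1C(=O)O)[C@]3(C)C(=C)C(C)(C)CCC3=O
F3 | step 13 | keto aldehyde methyl ester | O=CC1[C@H](C[C@](CC=C)(C(=O)OCc2ccccc2)[C@@H]1C(=O)OC)[C@]3(C)C(=C)C(C)(C)CCC3=O
F4 | step 17 | 1α-(4-nitrobenzoate) acetal | COC(OC)[C@@H]1[C@H](C[C@](CC=C)(C(=O)OCc2ccccc2)[C@H]1C(=O)OC)[C@]3(C)C(=C)C(C)(C)CC[C@@H]3OC(=O)c4ccc(cc4)[N+](=O)[O-]
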